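## Retrosynthetic overview

1. Target 15 is (2S)-2,3-dihydroamentoflavone; it is released last by hydrogenolysis of its hexabenzyl ether 14.
2. Flavanone ring C is disconnected at C3–C4 as an enantioselective intramolecular hydroacylation. The enabling feature is that C4 (the C=O) sits on ring A ortho to the ring oxygen O1, C3 is an unsubstituted CH2 and C2 carries one H. O1–C2H(aryl)–C3H2–C4(=O) is thus the retron of a salicylaldehyde C–H added across the C2=C3 bond of its 1-arylvinyl ether (H to C2, acyl to C3), so the achiral precursor 13 gains its only stereocentre in this step.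
3. The biaryl bond (ring B C3' to flavone C8) comes from Suzuki–Miyaura coupling of ring B boronate 12 with 8-iodo-tri-O-benzylapigenin 5.
4. Enol ether 11 comes from Mitsunobu etherification of salicylaldehyde 2 with racemic bromohydrin 9, then E2 loss of HBr.
5. Ring order: the flavone rings are bought as apigenin, the biaryl bond follows, and flavanone ring C is closed last (step 11), before deprotection.

Key step: step 11

Assumption: the route is written for the enantiomer of DTBM-SEGPHOS that delivers the (2S) product; the sense of induction cannot be predicted with certainty for this substrate class, and the choice is fixed on a model substrate.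

## Route

Step 1
Reactants: 1 2,4,6-trihydroxybenzaldehyde
Product: 2 2,4-bis(benzyloxy)-6-hydroxybenzaldehyde
Conditions: BnBr (2.05 equiv), K2CO3 (2.2 equiv), DMF, 0 °C to rt
Reagents that add atoms: benzyl bromide, BrCc1ccccc1
Why: Williamson etherification in which the 4-OH and one ortho OH are alkylated, while the remaining ortho OH is held in a hydrogen bond to the formyl group and should stay free with two equivalents of benzyl bromide.

Step 2
Reactants: 3 apigenin
Product: 4 5,7-bis(benzyloxy)-2-[4-(benzyloxy)phenyl]-4H-chromen-4-one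
Conditions: BnBr (4.5 equiv), K2CO3 (5 equiv), DMF, 80 °C
Reagents that add atoms: benzyl bromide, BrCc1ccccc1
Why: Williamson etherification in which the 7- and 4'-OH react fast and the chelated 5-OH is forced by excess reagent and heat.

Step 3
Reactants: 4 5,7-bis(benzyloxy)-2-[4-(benzyloxy)phenyl]-4H-chromen-4-one
Product: 5 5,7-bis(benzyloxy)-2-[4-(benzyloxy)phenyl]-8-iodo-4H-chromen-4-one
Conditions: NIS (1.1 equiv), CF3CO2H (0.2 equiv), CH2Cl2/MeCN, 0 °C to rt
Reagents that add atoms: N-iodosuccinimide, O=C1CCC(=O)N1I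
Why: Electrophilic aromatic iodination that should go to C8, which is activated by the 7-benzyloxy (ortho) and 5-benzyloxy (para) groups and is less hindered than C6 between two benzyloxy groups.

Step 4
Reactants: 6 1-(3-bromo-4-hydroxyphenyl)ethanone
Product: 7 1-[4-(benzyloxy)-3-bromophenyl]ethanone
Conditions: BnBr (1.1 equiv), K2CO3 (1.5 equiv), acetone, reflux
Reagents that add atoms: benzyl bromide, BrCc1ccccc1
Why: Williamson etherification of the only phenol.

Step 5
Reactants: 7 1-[4-(benzyloxy)-3-bromophenyl]ethanone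
Product: 8 1-[4-(benzyloxy)-3-bromophenyl]-2-bromoethanone
Conditions: CuBr2 (2.1 equiv), EtOAc/CHCl3 1:1, reflux
Reagents that add atoms: CuBr2, Br[Cu]Br
Why: Selective α-bromination of an aryl methyl ketone with CuBr2 through the copper enolate, the ring being deactivated by the acetyl group and bromine.

Step 6
Reactants: 8 1-[4-(benzyloxy)-3-bromophenyl]-2-bromoethanone
Product: 9 rac-1-[4-(benzyloxy)-3-bromophenyl]-2-bromoethanol
Conditions: NaBH4 (0.6 equiv), MeOH/THF, −10 °C to 0 °C; aq NH4Cl quench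
Reagents that add atoms: none
Why: Hydride reduction of the α-bromo ketone, with a cold, short reaction and mildly acidic quench to keep the bromohydrin from closing to the epoxide; the racemate suffices because this stereocentre is removed in step 8.

Step 7
Reactants: 9 rac-1-[4-(benzyloxy)-3-bromophenyl]-2-bromoethanol; 2 2,4-bis(benzyloxy)-6-hydroxybenzaldehyde
Product: 10 rac-2,4-bis(benzyloxy)-6-{1-[4-(benzyloxy)-3-bromophenyl]-2-bromoethoxy}benzaldehyde
Conditions: PPh3 (1.5 equiv), DIAD (1.5 equiv), THF, 0 °C to rt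
Reagents that add atoms: none
Why: Mitsunobu etherification in which the acidic chelated phenol attacks the activated benzylic carbon, directly or through the bromonium ion, both paths giving the same constitution while configuration is irrelevant here.

Step 8
Reactants: 10 rac-2,4-bis(benzyloxy)-6-{1-[4-(benzyloxy)-3-bromophenyl]-2-bromoethoxy}benzaldehyde
Product: 11 2,4-bis(benzyloxy)-6-({1-[4-(benzyloxy)-3-bromophenyl]ethenyl}oxy)benzaldehyde
Conditions: KOtBu (1.3 equiv), THF, −20 °C to 0 °C; chromatography on Et3N-deactivated silica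
Reagents that add atoms: none
Why: E2 dehydrobromination in which the only β-hydrogen is the benzylic C–H next to the ether oxygen, so the 1,1-disubstituted aryl enol ether is the only alkene that can form and the aldehyde cannot enolise.

Step 9
Reactants: 11 2,4-bis(benzyloxy)-6-({1-[4-(benzyloxy)-3-bromophenyl]ethenyl}oxy)benzaldehyde
Product: 12 2,4-bis(benzyloxy)-6-({1-[4-(benzyloxy)-3-(4,4,5,5-tetramethyl-1,3,2-dioxaborolan-2-yl)phenyl]ethenyl}oxy)benzaldehyde
Conditions: B2pin2 (1.2 equiv), Pd(dppf)Cl2 (3 mol %), KOAc (3 equiv), 1,4-dioxane, 85 °C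
Reagents that add atoms: bis(pinacolato)diboron, CC1(C)OB(OC1(C)C)B1OC(C)(C)C(C)(C)O1
Why: Miyaura borylation of the aryl bromide, which aldehyde and enol ether should tolerate under KOAc and zerovalent palladium.

Step 10
Reactants: 12 2,4-bis(benzyloxy)-6-({1-[4-(benzyloxy)-3-(4,4,5,5-tetramethyl-1,3,2-dioxaborolan-2-yl)phenyl]ethenyl}oxy)benzaldehyde; 5 5,7-bis(benzyloxy)-2-[4-(benzyloxy)phenyl]-8-iodo-4H-chromen-4-one
Product: 13 2,4-bis(benzyloxy)-6-[(1-{4-(benzyloxy)-3-[5,7-bis(benzyloxy)-2-(4-(benzyloxy)phenyl)-4-oxo-4H-chromen-8-yl]phenyl}ethenyl)oxy]benzaldehyde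
Conditions: Pd(OAc)2 (5 mol %), SPhos (10 mol %), K3PO4 (3 equiv), toluene/H2O 10:1, 80 °C
Reagents that add atoms: none
Why: Suzuki–Miyaura coupling in which SPhos should promote oxidative addition to the hindered 8-iodide and transmetalation of the ortho-alkoxy boronate, while the weak base leaves enol ether and aldehyde intact.

Step 11
Reactants: 13 2,4-bis(benzyloxy)-6-[(1-{4-(benzyloxy)-3-[5,7-bis(benzyloxy)-2-(4-(benzyloxy)phenyl)-4-oxo-4H-chromen-8-yl]phenyl}ethenyl)oxy]benzaldehyde
Product: 14 (2S)-5,7-bis(benzyloxy)-2-{4-(benzyloxy)-3-[5,7-bis(benzyloxy)-2-(4-(benzyloxy)phenyl)-4-oxo-4H-chromen-8-yl]phenyl}-2,3-dihydro-4H-chromen-4-one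
Conditions: [Rh(cod)Cl]2 (2.5 mol %), DTBM-SEGPHOS (5.5 mol %, antipode giving the (2S) product), NaB[C6H3(CF3)2]4 (5 mol %), dry THF, 60 °C
Reagents that add atoms: none
Why: Proposed new method: oxidative addition of the formyl C–H bond of 13 to the cationic monovalent rhodium bisphosphine complex should give an acyl rhodium hydride with the tethered enol-ether alkene chelated; hydride insertion then delivers H to the internal carbon C2 and Rh to the terminal carbon C3, and C–C reductive elimination from the seven-membered acyl–alkyl rhodacycle forms the C3–C4 bond. The closest known reaction type is the Rh/bisphosphine-catalysed enantioselective endo hydroacylation of ortho-allylbenzaldehydes carrying 1,1-disubstituted alkenes (to 3-substituted tetralones) and of N-vinylindole-2-carbaldehydes; an oxygen-tethered 1-arylvinyl ether giving a chroman-4-one has not been shown, hence the label. Flavanone ring C, the only ring formed, is closed in a formal 6-endo-trig mode with respect to the alkene. The new stereocentre C2 arises in the hydride insertion and is under catalyst control alone, the C2-symmetric ligand differentiating the two faces of the 1,1-disubstituted alkene of an achiral substrate. The step needs 6-endo over 5-exo regioselectivity and hydroacylation over decarbonylation: the 1-aryl group disfavours Rh–C bond formation at the fully substituted C2 (which would lead to a 2-methyl-2-arylbenzofuran-3-one), chelation of the alkene and the two ortho oxygen substituents on ring A should hold the acyl hydride against CO loss, and the electron-poor trisubstituted flavone alkene is remote from the aldehyde.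

Step 12
Reactants: 14 (2S)-5,7-bis(benzyloxy)-2-{4-(benzyloxy)-3-[5,7-bis(benzyloxy)-2-(4-(benzyloxy)phenyl)-4-oxo-4H-chromen-8-yl]phenyl}-2,3-dihydro-4H-chromen-4-one
Product: 15 (2S)-5,7-dihydroxy-2-{4-hydroxy-3-[5,7-dihydroxy-2-(4-hydroxyphenyl)-4-oxo-4H-chromen-8-yl]phenyl}-2,3-dihydro-4H-chromen-4-one
Conditions: H2 (1 atm), 10 % Pd/C, EtOAc/MeOH 1:1, rt, stopped at complete debenzylation
Reagents that add atoms: none
Why: Hydrogenolysis of six benzyl aryl ethers under neutral conditions, which cannot open or epimerise the flavanone ring, while the conjugated flavone alkene and both ketones should be reduced much more slowly than the O-benzyl groups.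

## Compound list

1 | 2,4,6-trihydroxybenzaldehyde | O=Cc1c(O)cc(O)cc1O | starting material
2 | 2,4-bis(benzyloxy)-6-hydroxybenzaldehyde | O=Cc1c(O)cc(OCc2ccccc2)cc1OCc1ccccc1 | intermediate
3 | apigenin | O=c1cc(-c2ccc(O)cc2)oc2cc(O)cc(O)c12 | starting material
4 | 5,7-bis(benzyloxy)-2-[4-(benzyloxy)phenyl]-4H-chromen-4-one | O=c1cc(-c2ccc(OCc3ccccc3)cc2)oc2cc(OCc3ccccc3)cc(OCc3ccccc3)c12 | intermediate
5 | 5,7-bis(benzyloxy)-2-[4-(benzyloxy)phenyl]-8-iodo-4H-chromen-4-one | O=c1cc(-c2ccc(OCc3ccccc3)cc2)oc2c(I)c(OCc3ccccc3)cc(OCc3ccccc3)c12 | intermediate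
6 | 1-(3-bromo-4-hydroxyphenyl)ethanone | CC(=O)c1ccc(O)c(Br)c1 | starting material
7 | 1-[4-(benzyloxy)-3-bromophenyl]ethanone | CC(=O)c1ccc(OCc2ccccc2)c(Br)c1 | intermediate
8 | 1-[4-(benzyloxy)-3-bromophenyl]-2-bromoethanone | O=C(CBr)c1ccc(OCc2ccccc2)c(Br)c1 | intermediate
9 | rac-1-[4-(benzyloxy)-3-bromophenyl]-2-bromoethanol | OC(CBr)c1ccc(OCc2ccccc2)c(Br)c1 | intermediate
10 | rac-2,4-bis(benzyloxy)-6-{1-[4-(benzyloxy)-3-bromophenyl]-2-bromoethoxy}benzaldehyde | O=Cc1c(OC(CBr)c2ccc(OCc3ccccc3)c(Br)c2)cc(OCc2ccccc2)cc1OCc1ccccc1 | intermediate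
11 | 2,4-bis(benzyloxy)-6-({1-[4-(benzyloxy)-3-bromophenyl]ethenyl}oxy)benzaldehyde | O=Cc1c(OC(=C)c2ccc(OCc3ccccc3)c(Br)c2)cc(OCc2ccccc2)cc1OCc1ccccc1 | intermediate
12 | 2,4-bis(benzyloxy)-6-({1-[4-(benzyloxy)-3-(4,4,5,5-tetramethyl-1,3,2-dioxaborolan-2-yl)phenyl]ethenyl}oxy)benzaldehyde | O=Cc1c(OC(=C)c2ccc(OCc3ccccc3)c(B3OC(C)(C)C(C)(C)O3)c2)cc(OCc2ccccc2)cc1OCc1ccccc1 | intermediate
13 | 2,4-bis(benzyloxy)-6-[(1-{4-(benzyloxy)-3-[5,7-bis(benzyloxy)-2-(4-(benzyloxy)phenyl)-4-oxo-4H-chromen-8-yl]phenyl}ethenyl)oxy]benzaldehyde | O=Cc1c(OC(=C)c2ccc(OCc3ccccc3)c(-c3c(OCc4ccccc4)cc(OCc4ccccc4)c4c(=O)cc(-c5ccc(OCc6ccccc6)cc5)oc34)c2)cc(OCc2ccccc2)cc1OCc1ccccc1 | intermediate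
14 | (2S)-5,7-bis(benzyloxy)-2-{4-(benzyloxy)-3-[5,7-bis(benzyloxy)-2-(4-(benzyloxy)phenyl)-4-oxo-4H-chromen-8-yl]phenyl}-2,3-dihydro-4H-chromen-4-one | O=C1C[C@@H](c2ccc(OCc3ccccc3)c(-c3c(OCc4ccccc4)cc(OCc4ccccc4)c4c(=O)cc(-c5ccc(OCc6ccccc6)cc5)oc34)c2)Oc2cc(OCc3ccccc3)cc(OCc3ccccc3)c21 | intermediate
15 | (2S)-5,7-dihydroxy-2-{4-hydroxy-3-[5,7-dihydroxy-2-(4-hydroxyphenyl)-4-oxo-4H-chromen-8-yl]phenyl}-2,3-dihydro-4H-chromen-4-one | O=C1C[C@@H](c2ccc(O)c(-c3c(O)cc(O)c4c(=O)cc(-c5ccc(O)cc5)oc34)c2)Oc2cc(O)cc(O)c21 | target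

## Step count and risks

Total step count: 12. Longest linear sequence: 9 steps (steps 4 to 12, from compound 6 to compound 15).

**Step 11 (key step).** The acyl rhodium hydride may lose CO before the C–C bond forms. Hydride insertion may take the opposite regiochemistry and lead to five-membered ring closure. Facial selectivity at the 1,1-disubstituted alkene may be poor. The Lewis-acidic cationic metal may also trigger hydrolysis or cationic cyclisation of the enol ether. The fallback uses known chemistry, sets out from compound 8 and comes back to the route at compound 14.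
- CBS reduction of 8 with (S)-2-methyl-CBS-oxazaborolidine and BH3·SMe2 (THF, 0 °C), the aryl group acting as the large substituent, should give (S)-1-[4-(benzyloxy)-3-bromophenyl]-2-bromoethanol F1.
- Mitsunobu etherification of this alcohol with phenol 2 (PPh3, DIAD, toluene, −20 °C to 0 °C), with inversion at the benzylic carbon, should give (R)-2,4-bis(benzyloxy)-6-{1-[4-(benzyloxy)-3-bromophenyl]-2-bromoethoxy}benzaldehyde F2.
- NHC-catalysed intramolecular alkylation of the aldehyde (3-benzyl-5-(2-hydroxyethyl)-4-methylthiazolium chloride, Cs2CO3, THF, rt) closes the same C3–C4 bond, the Breslow intermediate displacing the primary bromide without touching the stereocentre. It should give (2S)-5,7-bis(benzyloxy)-2-[4-(benzyloxy)-3-bromophenyl]-2,3-dihydro-4H-chromen-4-one F3.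
- Miyaura borylation (B2pin2, Pd(dppf)Cl2, KOAc, 1,4-dioxane, 80 °C) should give (2S)-5,7-bis(benzyloxy)-2-[4-(benzyloxy)-3-(4,4,5,5-tetramethyl-1,3,2-dioxaborolan-2-yl)phenyl]-2,3-dihydro-4H-chromen-4-one F4.
- Suzuki–Miyaura coupling of this boronate with iodide 5 (Pd(OAc)2, SPhos, K3PO4, toluene/H2O, 50 °C, kept mild to avoid base-induced ring opening of the flavanone) returns to 14.

**Step 10.** Oxidative addition to the doubly ortho-substituted 8-iodide may be slow, so protodeboronation of 12 and homocoupling can take over. Forcing conditions are limited by the enol ether and aldehyde. The fallback moves the biaryl coupling to the robust ketone stage; it sets out from compounds 7 and 5 and comes back at compound 13.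
- Miyaura borylation of 7 (B2pin2, Pd(dppf)Cl2, KOAc, 1,4-dioxane, 90 °C) should give 1-[4-(benzyloxy)-3-(4,4,5,5-tetramethyl-1,3,2-dioxaborolan-2-yl)phenyl]ethanone F5.
- Suzuki–Miyaura coupling with 5 under forcing conditions (Pd(OAc)2, SPhos, K3PO4, 1,4-dioxane/H2O, 100 °C) should give 8-[5-acetyl-2-(benzyloxy)phenyl]-5,7-bis(benzyloxy)-2-[4-(benzyloxy)phenyl]-4H-chromen-4-one F6.
- α-Bromination (PhNMe3Br3, THF, 0 °C) should give 5,7-bis(benzyloxy)-2-[4-(benzyloxy)phenyl]-8-[2-(benzyloxy)-5-(bromoacetyl)phenyl]-4H-chromen-4-one F7.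
- NaBH4 reduction (MeOH/THF, −20 °C, where the flavone carbonyl is not touched) should give rac-5,7-bis(benzyloxy)-2-[4-(benzyloxy)phenyl]-8-[2-(benzyloxy)-5-(2-bromo-1-hydroxyethyl)phenyl]-4H-chromen-4-one F8.
- Mitsunobu etherification with 2 (PPh3, DIAD, THF) should give rac-2,4-bis(benzyloxy)-6-(1-{4-(benzyloxy)-3-[5,7-bis(benzyloxy)-2-(4-(benzyloxy)phenyl)-4-oxo-4H-chromen-8-yl]phenyl}-2-bromoethoxy)benzaldehyde F9.
- E2 elimination with KOtBu (THF, −20 °C to 0 °C) gives 13.

**Step 12.** Over-reduction of the flavone C2=C3 bond or of the aryl ketones, or hydrogenolytic opening of the benzylic C2–O1 bond of ring C, may accompany the sixfold debenzylation. The fallback sets out from compound 14 and comes back at compound 15. It replaces hydrogen by Lewis-acid ether cleavage with BCl3 and pentamethylbenzene as benzyl-cation scavenger (CH2Cl2, −78 °C), which cannot reduce any group. It makes no compound outside the compound list (entry F0).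

## Further compounds

F1 | step 11 | (S)-1-[4-(benzyloxy)-3-bromophenyl]-2-bromoethanol | BrC[C@H](c1ccc(OCc2ccccc2)c(Br)c1)O
F2 | step 11 | (R)-2,4-bis(benzyloxy)-6-{1-[4-(benzyloxy)-3-bromophenyl]-2-bromoethoxy}benzaldehyde | BrC[C@@H](c1ccc(OCc2ccccc2)c(Br)c1)Oc1cc(OCc2ccccc2)cc(OCc2ccccc2)c1C=O
F3 | step 11 | (2S)-5,7-bis(benzyloxy)-2-[4-(benzyloxy)-3-bromophenyl]-2,3-dihydro-4H-chromen-4-one | O=C1C[C@@H](c2ccc(OCc3ccccc3)c(Br)c2)Oc2cc(OCc3ccccc3)cc(OCc3ccccc3)c21
F4 | step 11 | (2S)-5,7-bis(benzyloxy)-2-[4-(benzyloxy)-3-(4,4,5,5-tetramethyl-1,3,2-dioxaborolan-2-yl)phenyl]-2,3-dihydro-4H-chromen-4-one | O=C1C[C@@H](c2ccc(OCc3ccccc3)c(B3OC(C)(C)C(C)(C)O3)c2)Oc2cc(OCc3ccccc3)cc(OCc3ccccc3)c21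
F5 | step 10 | 1-[4-(benzyloxy)-3-(4,4,5,5-tetramethyl-1,3,2-dioxaborolan-2-yl)phenyl]ethanone | CC(=O)c1ccc(OCc2ccccc2)c(B2OC(C)(C)C(C)(C)O2)c1
F6 | step 10 | 8-[5-acetyl-2-(benzyloxy)phenyl]-5,7-bis(benzyloxy)-2-[4-(benzyloxy)phenyl]-4H-chromen-4-one | CC(=O)c1ccc(OCc2ccccc2)c(-c2c(OCc3ccccc3)cc(OCc3ccccc3)c3c(=O)cc(-c4ccc(OCc5ccccc5)cc4)oc23)c1
F7 | step 10 | 5,7-bis(benzyloxy)-2-[4-(benzyloxy)phenyl]-8-[2-(benzyloxy)-5-(bromoacetyl)phenyl]-4H-chromen-4-one | O=C(CBr)c1ccc(OCc2ccccc2)c(-c2c(OCc3ccccc3)cc(OCc3ccccc3)c3c(=O)cc(-c4ccc(OCc5ccccc5)cc4)oc23)c1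
F8 | step 10 | rac-5,7-bis(benzyloxy)-2-[4-(benzyloxy)phenyl]-8-[2-(benzyloxy)-5-(2-bromo-1-hydroxyethyl)phenyl]-4H-chromen-4-one | OC(CBr)c1ccc(OCc2ccccc2)c(-c2c(OCc3ccccc3)cc(OCc3ccccc3)c3c(=O)cc(-c4ccc(OCc5ccccc5)cc4)oc23)c1
F9 | step 10 | rac-2,4-bis(benzyloxy)-6-(1-{4-(benzyloxy)-3-[5,7-bis(benzyloxy)-2-(4-(benzyloxy)phenyl)-4-oxo-4H-chromen-8-yl]phenyl}-2-bromoethoxy)benzaldehyde | O=Cc1c(OC(CBr)c2ccc(OCc3ccccc3)c(-c3c(OCc4ccccc4)cc(OCc4ccccc4)c4c(=O)cc(-c5ccc(OCc6ccccc6)cc5)oc34)c2)cc(OCc2ccccc2)cc1OCc1ccccc1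
F0 | step 12 | none | none
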